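**Plan**

- Retrosynthesis: after removal of seven benzyl ethers and return of the C4 ketone to a methoxy-bearing sp3 carbon, ring C is cut at O1–C2 and C3–C4 into styrene, a methoxy donor and a ring A salicylaldehyde. The aldehyde is cut at its C8–CH2 and C6–CH2 bonds, and each chain at its aryl–CH2 bonds.
- Enabling feature: ring C is a benzopyran in which C2–C3 with the C2 phenyl is a styrene unit lying between O1 (the one free phenol of ring A) and C4. C4 is benzylic to the trioxygenated ring A and can therefore be the exocyclic carbon of an ortho-quinone methide.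
- Forward: one aryl boronate is benzylated twice (Suzuki–Miyaura) to give a two-ring and a three-ring chain chloride. The ring A aldehyde is iodinated next to its free OH and coupled (Negishi) with the short chain, then iodinated at its last free site and coupled with the long chain.
- Ring C is then closed in one operation from the aldehyde, trimethyl orthoformate and styrene. OMe/OH exchange, oxidation at C4 and hydrogenolysis finish the target.
- Stereochemistry: C2 (S), the only stereocentre of the target, is set in the [4+2] step by a chiral N-triflyl phosphoramide anion. The C4 centre is transient.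

Key step: step 14

Abbreviations: Bn = benzyl; SC = 2-(benzyloxy)-5-[2-(benzyloxy)benzyl]benzyl (short chain); LC = 2-(benzyloxy)-5-{2-(benzyloxy)-5-[2-(benzyloxy)benzyl]benzyl}benzyl (long chain).

Assumption: the phosphoramide antipode that favours the 2S product, assigned by a test reaction, is used for step 14; nothing else in the route changes with this choice.

Remark: compound 24 is carried on as the mixture of its two C4 epimers, because C4 becomes the carbonyl carbon in step 16.

**Route**

Step 1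
Reactants: 1 salicyl alcohol
Product: 2 [2-(benzyloxy)phenyl]methanol
Conditions: BnBr, K2CO3, acetone, reflux
Reagents that add atoms: benzyl bromide, BrCc1ccccc1
Why: Williamson etherification in which K2CO3 deprotonates only the phenol, so the benzylic alcohol should stay free.

Step 2
Reactants: 2 [2-(benzyloxy)phenyl]methanol
Product: 3 1-(benzyloxy)-2-(chloromethyl)benzene
Conditions: SOCl2, CH2Cl2, 0 °C to 25 °C
Reagents that add atoms: thionyl chloride, O=S(Cl)Cl
Why: Chlorodehydroxylation of a benzylic alcohol through its chlorosulfite, under which an aryl benzyl ether is inert.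

Step 3
Reactants: 4 5-bromo-2-hydroxybenzyl alcohol
Product: 5 [2-(benzyloxy)-5-bromophenyl]methanol
Conditions: BnBr, K2CO3, acetone, reflux
Reagents that add atoms: benzyl bromide, BrCc1ccccc1
Why: Williamson etherification selective for the phenolic oxygen, as in step 1.

Step 4
Reactants: 5 [2-(benzyloxy)-5-bromophenyl]methanol
Product: 6 [2-(benzyloxy)-5-(4,4,5,5-tetramethyl-1,3,2-dioxaborolan-2-yl)phenyl]methanol
Conditions: B2pin2, Pd(dppf)Cl2, KOAc, 1,4-dioxane, 85 °C
Reagents that add atoms: bis(pinacolato)diboron, CC1(C)OB(OC1(C)C)B1OC(C)(C)C(C)(C)O1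
Why: Miyaura borylation, in which zerovalent palladium inserts into the aryl bromide and acetate-assisted transmetalation delivers the boryl group, a free hydroxymethyl group being tolerated.

Step 5
Reactants: 6 [2-(benzyloxy)-5-(4,4,5,5-tetramethyl-1,3,2-dioxaborolan-2-yl)phenyl]methanol; 3 1-(benzyloxy)-2-(chloromethyl)benzene
Product: 7 {2-(benzyloxy)-5-[2-(benzyloxy)benzyl]phenyl}methanol (SC–OH)
Conditions: Pd(dppf)Cl2, K2CO3, 1,4-dioxane/H2O, 80 °C
Reagents that add atoms: none
Why: Suzuki–Miyaura sp2–sp3 coupling of an aryl boronate with a benzylic chloride, which adds readily to palladium and has no β-hydrogen, so the diarylmethane should form cleanly.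

Step 6
Reactants: 7 {2-(benzyloxy)-5-[2-(benzyloxy)benzyl]phenyl}methanol
Product: 8 1-(benzyloxy)-4-[2-(benzyloxy)benzyl]-2-(chloromethyl)benzene (SC–Cl)
Conditions: SOCl2, CH2Cl2, 0 °C to 25 °C
Reagents that add atoms: thionyl chloride, O=S(Cl)Cl
Why: Chlorodehydroxylation of the benzylic alcohol as in step 2, the alkoxyarene rings being too weakly nucleophilic to be alkylated without a Lewis acid.

Step 7
Reactants: 6 [2-(benzyloxy)-5-(4,4,5,5-tetramethyl-1,3,2-dioxaborolan-2-yl)phenyl]methanol; 8 SC–Cl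
Product: 9 (2-(benzyloxy)-5-{2-(benzyloxy)-5-[2-(benzyloxy)benzyl]benzyl}phenyl)methanol (LC–OH)
Conditions: Pd(dppf)Cl2, K2CO3, 1,4-dioxane/H2O, 80 °C
Reagents that add atoms: none
Why: Second Suzuki–Miyaura benzylation of the same boronate, which lengthens the chain by one hydroxybenzyl unit exactly as in step 5.

Step 8
Reactants: 9 LC–OH
Product: 10 1-(benzyloxy)-4-{2-(benzyloxy)-5-[2-(benzyloxy)benzyl]benzyl}-2-(chloromethyl)benzene (LC–Cl)
Conditions: SOCl2, CH2Cl2, 0 °C to 25 °C
Reagents that add atoms: thionyl chloride, O=S(Cl)Cl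
Why: Chlorodehydroxylation of the benzylic alcohol as in steps 2 and 6.

Step 9
Reactants: 11 2,4,6-trihydroxybenzaldehyde
Product: 12 4,6-bis(benzyloxy)-2-hydroxybenzaldehyde
Conditions: BnBr (2 equiv), K2CO3, DMF, 0 °C to 25 °C
Reagents that add atoms: benzyl bromide, BrCc1ccccc1
Why: Williamson etherification that should stop at the dibenzyl ether, because the last ortho hydroxyl is locked in a hydrogen bond to the formyl oxygen and is the least nucleophilic.

Step 10
Reactants: 12 4,6-bis(benzyloxy)-2-hydroxybenzaldehyde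
Product: 13 4,6-bis(benzyloxy)-2-hydroxy-3-iodobenzaldehyde
Conditions: N-iodosuccinimide, CF3CO2H (cat.), MeCN, 0 °C
Reagents that add atoms: N-iodosuccinimide, O=C1CCC(=O)N1I
Why: Electrophilic aromatic iodination, which in 2-hydroxy-4,6-dialkoxyaryl carbonyl compounds is expected at C3 between the small hydroxyl and one ether rather than at C5 between two benzyloxy groups.

Step 11
Reactants: 13 4,6-bis(benzyloxy)-2-hydroxy-3-iodobenzaldehyde; 8 SC–Cl
Product: 15 4,6-bis(benzyloxy)-2-hydroxy-3-(SC)benzaldehyde, via short-chain benzylzinc chloride 14 (not isolated)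
Conditions: 8, Zn dust, LiCl, THF, 25 °C; then 13, Pd(OAc)2, SPhos, THF, 25 °C, slow addition of 14
Reagents that add atoms: none
Why: Negishi coupling, in which the palladium/SPhos-catalysed transfer of a benzylzinc halide to the aryl iodide should outpace both its protonation by the chelated phenol and its uncatalysed addition to the electron-rich, hydrogen-bonded formyl group.

Step 12
Reactants: 15 4,6-bis(benzyloxy)-2-hydroxy-3-(SC)benzaldehyde
Product: 16 4,6-bis(benzyloxy)-2-hydroxy-5-iodo-3-(SC)benzaldehyde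
Conditions: N-iodosuccinimide, DMF, 0 °C to 25 °C
Reagents that add atoms: N-iodosuccinimide, O=C1CCC(=O)N1I
Why: Electrophilic aromatic iodination at the only free carbon of ring A, which with three oxygen donors is far more nucleophilic than the mono-alkoxy rings of the chain, so no acid activator is used.

Step 13
Reactants: 16 4,6-bis(benzyloxy)-2-hydroxy-5-iodo-3-(SC)benzaldehyde; 10 LC–Cl
Product: 18 4,6-bis(benzyloxy)-2-hydroxy-5-(LC)-3-(SC)benzaldehyde, via long-chain benzylzinc chloride 17 (not isolated)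
Conditions: 10, Zn dust, LiCl, THF, 25 °C; then 16, Pd(OAc)2, SPhos, THF, 25 °C to 40 °C, slow addition of 17
Reagents that add atoms: none
Why: Negishi coupling as in step 11, with the bulky electron-rich biaryl phosphine chosen because it supports coupling at aryl halides that carry two ortho substituents.

Step 14
Reactants: 18 4,6-bis(benzyloxy)-2-hydroxy-5-(LC)-3-(SC)benzaldehyde; 19 styrene; 20 trimethyl orthoformate
Product: 23 (2S,4S)-5,7-bis(benzyloxy)-4-methoxy-6-(LC)-8-(SC)-2-phenylchromane (cis-4-methoxyflavan), via dimethyl acetal 21 (not isolated), via 4-methoxy ortho-quinone methide 22 (not isolated)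
Conditions: 3,3'-bis(2,4,6-triisopropylphenyl)-1,1'-binaphthyl-2,2'-diyl N-triflylphosphoramide (10 mol %, the one antipode that leads to 2S), 19 (5 equiv), 20 (2 equiv), 5 Å MS, toluene, −40 °C to −20 °C
Reagents that add atoms: none
Why: Proposed new method: the acid should turn the formyl group of 18 with 20 into acetal 21 and then, by loss of methanol assisted by the free phenol (the future O1) and the ether oxygens on C5 and C7, into the 4-methoxy ortho-quinone methide 22, held in its O-protonated form as a hydrogen-bonded contact ion pair with the chiral phosphoramide anion. Styrene then adds in an inverse-electron-demand hetero-Diels–Alder reaction, concerted but asynchronous or stepwise through the benzylic cation, its CH2 carbon bonding to C4 and its benzylic carbon to O1, so that ring C closes as a six-membered pyran by [4+2] cycloaddition with the O1–C2 bond formed last. The closest known reaction types are the acid-promoted racemic condensation of salicylaldehydes, orthoformates and styrenes to cis-4-alkoxyflavans and the chiral-Brønsted-acid-catalysed [4+2] addition of aryl-substituted ortho-quinone methides to styrenes. C2 is controlled by the catalyst, whose 3,3'-aryl groups should screen one face of the ion-paired quinone methide so that the phenyl-bearing carbon is delivered to O1 in the 2S sense, while C4 follows from the endo approach of the phenyl group (cis to methoxy) and is of no lasting consequence because it ends as the carbonyl carbon. The step needs regio-, chemo- and enantioselectivity: the regiochemistry is secured by the polarisation of styrene and by O1 being the only free phenol, self-condensation at ring A is blocked because C6 and C8 already carry the chains, and the enantioselectivity rests on the hydrogen bond between the O1–H group and the confined anion.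

Step 15
Reactants: 23 (2S,4S)-5,7-bis(benzyloxy)-4-methoxy-6-(LC)-8-(SC)-2-phenylchromane
Product: 24 (2S)-5,7-bis(benzyloxy)-6-(LC)-8-(SC)-2-phenylchroman-4-ol (both C4 epimers)
Conditions: p-TsOH·H2O (10 mol %), THF/H2O 4:1, 25 °C, dilute
Reagents that add atoms: water, O
Why: Acid-catalysed SN1 solvolysis of a benzylic methyl ether, in which the C4 cation stabilised by O1 and the C5 and C7 oxygens should be captured by the large excess of water while C2 is not touched.

Step 16
Reactants: 24 (2S)-5,7-bis(benzyloxy)-6-(LC)-8-(SC)-2-phenylchroman-4-ol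
Product: 25 (2S)-5,7-bis(benzyloxy)-6-(LC)-8-(SC)-2-phenylchroman-4-one
Conditions: Dess–Martin periodinane, CH2Cl2, 0 °C to 25 °C
Reagents that add atoms: none
Why: Dess–Martin oxidation of a secondary benzylic alcohol, which converges both C4 epimers on the ketone under non-basic conditions that should not open the flavanone to its chalcone and so leave C2 intact.

Step 17
Reactants: 25 (2S)-5,7-bis(benzyloxy)-6-(LC)-8-(SC)-2-phenylchroman-4-one
Product: 26 sarmentosumin D
Conditions: H2 (1 atm), Pd/C (10 wt %), EtOAc/MeOH, 25 °C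
Reagents that add atoms: none
Why: Catalytic hydrogenolysis of seven aryl benzyl ethers, which should be faster than cleavage of the O1–C2 bond or reduction of the hydrogen-bonded C4 ketone and runs in a neutral medium that does not racemise the 5-hydroxyflavanone.

**Compound list**

1 | salicyl alcohol (2-hydroxybenzyl alcohol) | OCc1ccccc1O | starting material
2 | [2-(benzyloxy)phenyl]methanol | OCc1ccccc1OCc1ccccc1 | intermediate
3 | 1-(benzyloxy)-2-(chloromethyl)benzene | ClCc1ccccc1OCc1ccccc1 | intermediate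
4 | 5-bromo-2-hydroxybenzyl alcohol | OCc1cc(Br)ccc1O | starting material
5 | [2-(benzyloxy)-5-bromophenyl]methanol | OCc1cc(Br)ccc1OCc1ccccc1 | intermediate
6 | [2-(benzyloxy)-5-(4,4,5,5-tetramethyl-1,3,2-dioxaborolan-2-yl)phenyl]methanol | OCc1cc(B2OC(C)(C)C(C)(C)O2)ccc1OCc1ccccc1 | intermediate
7 | {2-(benzyloxy)-5-[2-(benzyloxy)benzyl]phenyl}methanol (SC–OH) | OCc1cc(Cc2ccccc2OCc2ccccc2)ccc1OCc1ccccc1 | intermediate
8 | 1-(benzyloxy)-4-[2-(benzyloxy)benzyl]-2-(chloromethyl)benzene (SC–Cl) | ClCc1cc(Cc2ccccc2OCc2ccccc2)ccc1OCc1ccccc1 | intermediate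
9 | (2-(benzyloxy)-5-{2-(benzyloxy)-5-[2-(benzyloxy)benzyl]benzyl}phenyl)methanol (LC–OH) | OCc1cc(Cc2cc(Cc3ccccc3OCc3ccccc3)ccc2OCc2ccccc2)ccc1OCc1ccccc1 | intermediate
10 | 1-(benzyloxy)-4-{2-(benzyloxy)-5-[2-(benzyloxy)benzyl]benzyl}-2-(chloromethyl)benzene (LC–Cl) | ClCc1cc(Cc2cc(Cc3ccccc3OCc3ccccc3)ccc2OCc2ccccc2)ccc1OCc1ccccc1 | intermediate
11 | 2,4,6-trihydroxybenzaldehyde | O=Cc1c(O)cc(O)cc1O | starting material
12 | 4,6-bis(benzyloxy)-2-hydroxybenzaldehyde | O=Cc1c(O)cc(OCc2ccccc2)cc1OCc1ccccc1 | intermediate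
13 | 4,6-bis(benzyloxy)-2-hydroxy-3-iodobenzaldehyde | O=Cc1c(O)c(I)c(OCc2ccccc2)cc1OCc1ccccc1 | intermediate
14 | short-chain benzylzinc chloride SC–ZnCl, {2-(benzyloxy)-5-[2-(benzyloxy)benzyl]benzyl}zinc chloride | Cl[Zn]Cc1cc(Cc2ccccc2OCc2ccccc2)ccc1OCc1ccccc1 | intermediate
15 | 4,6-bis(benzyloxy)-2-hydroxy-3-(SC)benzaldehyde | O=Cc1c(O)c(Cc2cc(Cc3ccccc3OCc3ccccc3)ccc2OCc2ccccc2)c(OCc2ccccc2)cc1OCc1ccccc1 | intermediate
16 | 4,6-bis(benzyloxy)-2-hydroxy-5-iodo-3-(SC)benzaldehyde | O=Cc1c(O)c(Cc2cc(Cc3ccccc3OCc3ccccc3)ccc2OCc2ccccc2)c(OCc2ccccc2)c(I)c1OCc1ccccc1 | intermediate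
17 | long-chain benzylzinc chloride LC–ZnCl | Cl[Zn]Cc1cc(Cc2cc(Cc3ccccc3OCc3ccccc3)ccc2OCc2ccccc2)ccc1OCc1ccccc1 | intermediate
18 | 4,6-bis(benzyloxy)-2-hydroxy-5-(LC)-3-(SC)benzaldehyde | O=Cc1c(O)c(Cc2cc(Cc3ccccc3OCc3ccccc3)ccc2OCc2ccccc2)c(OCc2ccccc2)c(Cc2cc(Cc3cc(Cc4ccccc4OCc4ccccc4)ccc3OCc3ccccc3)ccc2OCc2ccccc2)c1OCc1ccccc1 | intermediate
19 | styrene | C=Cc1ccccc1 | starting material
20 | trimethyl orthoformate | COC(OC)OC | starting material
21 | 3,5-bis(benzyloxy)-2-(dimethoxymethyl)-4-(LC)-6-(SC)phenol (dimethyl acetal of 18) | COC(OC)c1c(O)c(Cc2cc(Cc3ccccc3OCc3ccccc3)ccc2OCc2ccccc2)c(OCc2ccccc2)c(Cc2cc(Cc3cc(Cc4ccccc4OCc4ccccc4)ccc3OCc3ccccc3)ccc2OCc2ccccc2)c1OCc1ccccc1 | intermediate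
22 | 3,5-bis(benzyloxy)-6-(methoxymethylidene)-4-(LC)-2-(SC)cyclohexa-2,4-dien-1-one (4-methoxy ortho-quinone methide; geometry of the exocyclic enol ether not defined) | COC=C1C(=O)C(Cc2cc(Cc3ccccc3OCc3ccccc3)ccc2OCc2ccccc2)=C(OCc2ccccc2)C(Cc2cc(Cc3cc(Cc4ccccc4OCc4ccccc4)ccc3OCc3ccccc3)ccc2OCc2ccccc2)=C1OCc1ccccc1 | intermediate
23 | (2S,4S)-5,7-bis(benzyloxy)-4-methoxy-6-(LC)-8-(SC)-2-phenylchromane (cis-4-methoxyflavan) | CO[C@H]1C[C@@H](c2ccccc2)Oc2c(Cc3cc(Cc4ccccc4OCc4ccccc4)ccc3OCc3ccccc3)c(OCc3ccccc3)c(Cc3cc(Cc4cc(Cc5ccccc5OCc5ccccc5)ccc4OCc4ccccc4)ccc3OCc3ccccc3)c(OCc3ccccc3)c21 | intermediate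
24 | (2S)-5,7-bis(benzyloxy)-6-(LC)-8-(SC)-2-phenylchroman-4-ol (mixture of C4 epimers, C4 left undefined) | OC1C[C@@H](c2ccccc2)Oc2c(Cc3cc(Cc4ccccc4OCc4ccccc4)ccc3OCc3ccccc3)c(OCc3ccccc3)c(Cc3cc(Cc4cc(Cc5ccccc5OCc5ccccc5)ccc4OCc4ccccc4)ccc3OCc3ccccc3)c(OCc3ccccc3)c21 | intermediate
25 | (2S)-5,7-bis(benzyloxy)-6-(LC)-8-(SC)-2-phenylchroman-4-one | O=C1C[C@@H](c2ccccc2)Oc2c(Cc3cc(Cc4ccccc4OCc4ccccc4)ccc3OCc3ccccc3)c(OCc3ccccc3)c(Cc3cc(Cc4cc(Cc5ccccc5OCc5ccccc5)ccc4OCc4ccccc4)ccc3OCc3ccccc3)c(OCc3ccccc3)c21 | intermediate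
26 | sarmentosumin D, (2S)-5,7-dihydroxy-8-[2-hydroxy-5-(2-hydroxybenzyl)benzyl]-6-{2-hydroxy-5-[2-hydroxy-5-(2-hydroxybenzyl)benzyl]benzyl}-2-phenylchroman-4-one | O=C1C[C@@H](c2ccccc2)Oc2c(Cc3cc(Cc4ccccc4O)ccc3O)c(O)c(Cc3cc(Cc4cc(Cc5ccccc5O)ccc4O)ccc3O)c(O)c21 | target

**Step count and risks**

Total step count: 17.
Longest linear sequence: 11 steps (steps 3, 4, 5, 6, 7, 8, 13, 14, 15, 16, 17).

Steps most likely to fail:

1. Step 14 (the proposed new method). What may go wrong: weak enantioface discrimination within the ion pair, or slow capture of the strongly stabilised quinone methide by styrene, so that acid-induced oligomerisation of styrene takes over. The fallback uses known chemistry, sets out from 18 and rejoins the route at 25. Addition of MeMgBr (excess, THF, 0 °C) to the formyl group should give the secondary benzylic alcohol F1, which is oxidised without delay with MnO2 in CH2Cl2 to the 2-hydroxyaryl methyl ketone F2. Condensation with N,N-dimethylformamide dimethyl acetal (toluene, 100 °C) should give the enaminone F3, and HCl in CH2Cl2 should close it to the chromone F4 with loss of dimethylamine. A palladium-catalysed asymmetric conjugate addition of phenylboronic acid (Pd(OCOCF3)2, the t-butyl pyridine-oxazoline ligand of the handedness that gives 2S, NH4PF6, H2O, 1,2-dichloroethane, 60 °C) then sets C2 and gives the protected flavanone 25 directly, so that steps 15 and 16 fall away.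

2. Step 13. What may go wrong: slow oxidative addition and transmetalation at the iodide flanked by two benzyloxy groups, so that the benzylzinc reagent is lost to protonation by the phenol, to addition to the formyl group or to homocoupling. The fallback sets out from 10 and rejoins the route at 18. Palladium-catalysed borylation of chloride 10 (B2pin2, Pd(dba)2, tris(4-methoxyphenyl)phosphine, KOAc, toluene, 50 °C) should give the isolable pinacol benzylboronate F5. A Suzuki–Miyaura coupling of it with iodide 16 under aqueous base (Pd(OAc)2, SPhos, K3PO4, toluene/H2O, 90 °C) should give 18, the boron reagent being indifferent to the phenol and the aldehyde.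

3. Step 15. What may go wrong: loss of a proton from C3 of the C4 cation (elimination of methanol to the flav-3-ene) or capture of the cation by an alkoxyarene ring of a chain in place of water. The fallback sets out from 23 and rejoins the route at 24. The elimination is made the intended path (pyridinium p-toluenesulfonate, 4 Å MS, toluene, 60 °C) to give the (2S)-flav-3-ene F6. A Mukaiyama hydration (Co(acac)2, PhSiH3, O2, THF, 25 °C) then returns oxygen to C4 through the benzylic C4 radical and should give 24; any ketone formed alongside is 25 itself.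

**Further compounds**

F1 | step 14 | 1-[4,6-bis(benzyloxy)-2-hydroxy-5-(LC)-3-(SC)phenyl]ethanol (carbinol centre undefined) | CC(O)c1c(O)c(Cc2cc(Cc3ccccc3OCc3ccccc3)ccc2OCc2ccccc2)c(OCc2ccccc2)c(Cc2cc(Cc3cc(Cc4ccccc4OCc4ccccc4)ccc3OCc3ccccc3)ccc2OCc2ccccc2)c1OCc1ccccc1
F2 | step 14 | 1-[4,6-bis(benzyloxy)-2-hydroxy-5-(LC)-3-(SC)phenyl]ethanone | CC(=O)c1c(O)c(Cc2cc(Cc3ccccc3OCc3ccccc3)ccc2OCc2ccccc2)c(OCc2ccccc2)c(Cc2cc(Cc3cc(Cc4ccccc4OCc4ccccc4)ccc3OCc3ccccc3)ccc2OCc2ccccc2)c1OCc1ccccc1
F3 | step 14 | (E)-1-[4,6-bis(benzyloxy)-2-hydroxy-5-(LC)-3-(SC)phenyl]-3-(dimethylamino)prop-2-en-1-one | CN(C)/C=C/C(=O)c1c(O)c(Cc2cc(Cc3ccccc3OCc3ccccc3)ccc2OCc2ccccc2)c(OCc2ccccc2)c(Cc2cc(Cc3cc(Cc4ccccc4OCc4ccccc4)ccc3OCc3ccccc3)ccc2OCc2ccccc2)c1OCc1ccccc1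
F4 | step 14 | 5,7-bis(benzyloxy)-6-(LC)-8-(SC)-4H-chromen-4-one | O=c1ccoc2c(Cc3cc(Cc4ccccc4OCc4ccccc4)ccc3OCc3ccccc3)c(OCc3ccccc3)c(Cc3cc(Cc4cc(Cc5ccccc5OCc5ccccc5)ccc4OCc4ccccc4)ccc3OCc3ccccc3)c(OCc3ccccc3)c12
F5 | step 13 | 2-(LC)-4,4,5,5-tetramethyl-1,3,2-dioxaborolane (pinacol benzylboronate of the long chain) | CC1(C)OB(Cc2cc(Cc3cc(Cc4ccccc4OCc4ccccc4)ccc3OCc3ccccc3)ccc2OCc2ccccc2)OC1(C)C
F6 | step 15 | (2S)-5,7-bis(benzyloxy)-6-(LC)-8-(SC)-2-phenyl-2H-chromene (flav-3-ene) | C1=C[C@@H](c2ccccc2)Oc2c(Cc3cc(Cc4ccccc4OCc4ccccc4)ccc3OCc3ccccc3)c(OCc3ccccc3)c(Cc3cc(Cc4cc(Cc5ccccc5OCc5ccccc5)ccc4OCc4ccccc4)ccc3OCc3ccccc3)c(OCc3ccccc3)c21
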